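**Retrosynthetic overview**

- Numbering (eudesmane): ring A = C1, C2, C3, C4, C5, C10. Ring B = C5, C6, C7, C8, C9, C10. C11 is the carbinol carbon on C7, and C1' is the benzylic carbon on C1.
- Late disconnections: both CHO groups (Vilsmeier–Haack), the three benzyl ethers, C1'–H (hydride to the benzylic cation) and C1'–isobutyl (organocerium) lead back to a 1-aroyl-eudesm-5-en-11-ol.
- Key disconnection: one operation undoes C1–C10 (ring A), C4–H, C1'=O and C11–OH and re-ties C6–C11. This gives a tertiary allylic alcohol in which a 2-carene (ring B plus a temporary C6–C7–C11 gem-dimethylcyclopropane) carries a 4-arylbut-3-ynyl chain. It comes from 2-acetyl-2-carene and a homopropargyl Grignard reagent.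
- Enabling feature: the array C5=C6–C7–C11(OH) of ring B is the product pattern of a C5 cyclopropylcarbinyl cation opening a C6–C7–C11 cyclopropane. Ring A (methyl on C4, C1' on C1, para) is a terpinyl ring that closes from a linalyl-type C4–C5–C10 allyl cation. The C4=C5 alkene left by that closure is the trigger for the opening.
- Ring order: the aromatic ring and ring B are bought (tribenzyl phloroglucinol, (S)-carvone). The temporary cyclopropane is made next. Ring A is closed last, while the cyclopropane is opened.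

Key step: step 9

Assumption: 1,3,5-tris(benzyloxy)benzene is taken as a purchasable phloroglucinol ether. Descriptors in the eudesmane-type names use the numbering given above.

Step 1
Reactants: 1 (S)-(+)-carvone
Product: 2 (5S)-5-(2-chloropropan-2-yl)-2-methylcyclohex-2-en-1-one
Conditions: HCl (g), CH2Cl2, 0 °C
Reagents that add atoms: hydrogen chloride, Cl
Why: Markovnikov hydrochlorination: only the electron-rich 1,1-disubstituted alkene is protonated (tertiary cation), the enone alkene is inert, and the carvone stereocentre (later C7) is not touched.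

Step 2
Reactants: 2 (5S)-5-(2-chloropropan-2-yl)-2-methylcyclohex-2-en-1-one
Product: 3 (1R,6S)-3,7,7-trimethylbicyclo[4.1.0]hept-3-en-2-one (car-3-en-2-one)
Conditions: LiN(i-Pr)2, THF–DMPU, −78 °C → rt
Reagents that add atoms: none
Why: Intramolecular enolate alkylation (3-exo-tet, carone-type cyclopropane closure): kinetic deprotonation at the alpha' CH2 puts the nucleophile next to the carbon that bears the tertiary chloride, and a three-membered ring on a cyclohexenone can only be cis-fused, so the new centre (later C6) follows from the carvone centre.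

Step 3
Reactants: 3 (1R,6S)-3,7,7-trimethylbicyclo[4.1.0]hept-3-en-2-one
Product: 5 (1R,6S)-3,7,7-trimethylbicyclo[4.1.0]hept-2-en-2-yl trifluoromethanesulfonate, via lithium enolate 4 (not isolated)
Conditions: LiBH(s-Bu)3, THF, −78 °C; then PhNTf2, −78 °C → rt
Reagents that add atoms: N-phenylbis(trifluoromethanesulfonimide), O=S(=O)(N(c1ccccc1)S(=O)(=O)C(F)(F)F)C(F)(F)F
Why: Conjugate hydride reduction of a beta-unsubstituted 2-methylcyclohexenone followed by O-triflation of the regiodefined enolate (reductive enol triflate formation), which fixes the tetrasubstituted C5=C10 alkene next to the cyclopropane.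

Step 4
Reactants: 5 (1R,6S)-3,7,7-trimethylbicyclo[4.1.0]hept-2-en-2-yl trifluoromethanesulfonate
Product: 7 1-[(1R,6S)-3,7,7-trimethylbicyclo[4.1.0]hept-2-en-2-yl]ethan-1-one (2-acetyl-2-carene), via ethoxydiene 6 (not isolated)
Conditions: CH2=C(OEt)SnBu3, Pd(PPh3)4 (cat.), LiCl, THF, reflux; then 1 M HCl, THF, 0 °C
Reagents that add atoms: tributyl(1-ethoxyvinyl)stannane, CCCC[Sn](CCCC)(CCCC)C(=C)OCC; water, O
Why: Stille coupling of the alkenyl triflate with an acetyl anion equivalent, then enol ether hydrolysis with acid that is too weak and too brief to open the cyclopropane, whose alkene is deactivated as soon as the acetyl group appears.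

Step 5
Reactants: 8 1,3,5-tris(benzyloxy)benzene
Product: 9 1,3,5-tris(benzyloxy)-2-iodobenzene
Conditions: NIS, CH2Cl2, 0 °C, dark
Reagents that add atoms: N-iodosuccinimide, O=C1CCC(=O)N1I
Why: Electrophilic aromatic iodination of a very electron-rich arene whose three free positions are equivalent, so one equivalent of NIS should stop at the mono-iodide.

Step 6
Reactants: 9 1,3,5-tris(benzyloxy)-2-iodobenzene; 10 but-3-yn-1-ol
Product: 11 4-[2,4,6-tris(benzyloxy)phenyl]but-3-yn-1-ol
Conditions: PdCl2(PPh3)2 (cat.), CuI (cat.), Et3N, THF, 50 °C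
Reagents that add atoms: none
Why: Sonogashira coupling of an aryl iodide with a terminal alkyne, which tolerates the free primary alcohol.

Step 7
Reactants: 11 4-[2,4,6-tris(benzyloxy)phenyl]but-3-yn-1-ol
Product: 12 1,3,5-tris(benzyloxy)-2-(4-bromobut-1-yn-1-yl)benzene
Conditions: CBr4, PPh3, CH2Cl2, 0 °C
Reagents that add atoms: carbon tetrabromide, BrC(Br)(Br)Br
Why: Appel bromination of a primary alcohol under neutral conditions that leave the alkyne and the benzyl ethers alone.

Step 8
Reactants: 12 1,3,5-tris(benzyloxy)-2-(4-bromobut-1-yn-1-yl)benzene; 7 2-acetyl-2-carene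
Product: 14 6-[2,4,6-tris(benzyloxy)phenyl]-2-[(1R,6S)-3,7,7-trimethylbicyclo[4.1.0]hept-2-en-2-yl]hex-5-yn-2-ol (both carbinol epimers), via Grignard reagent 13 (not isolated)
Conditions: Mg, THF, rt; then LaCl3·2LiCl, 7, THF, −20 °C; pH 7 buffer
Reagents that add atoms: none
Why: Grignard formation from a primary homopropargylic bromide and lanthanum-assisted 1,2-addition to the methyl ketone, in which LaCl3·2LiCl suppresses enolisation and the fully substituted beta carbon rules out 1,4-addition; the new carbinol centre (C4) needs no control because it is ionised in step 9.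

Step 9
Reactants: 14 6-[2,4,6-tris(benzyloxy)phenyl]-2-[(1R,6S)-3,7,7-trimethylbicyclo[4.1.0]hept-2-en-2-yl]hex-5-yn-2-ol
Product: 17 (1S,4R,7S,10R)-1-[2,4,6-tris(benzyloxy)benzoyl]eudesm-5-en-11-ol, via enol trifluoroacetate 15 (not isolated), via cyclopropane ketone 16 (not isolated)
Conditions: CF3CO2H, CH2Cl2, −78 → −30 °C; then THF–H2O, HClO4 (0.5 M), 0 °C → rt
Reagents that add atoms: water, O
Why: Proposed new method: CF3CO2H ionises the tertiary allylic alcohol to a pentasubstituted C4–C5–C10 allyl cation whose C10 terminus is captured by C1 of the aryl alkyne, the aryl-stabilised vinyl cation at C1' collapses with trifluoroacetate to 15, aqueous acid hydrolyses 15 to ketone 16, and protonation of the new C4=C5 alkene at C4 gives the C5 cyclopropylcarbinyl cation, which opens by C6–C11 cleavage to the C5=C6 alkene and a tertiary C11 cation that water quenches. The closest known reaction types are the linalyl-to-terpinyl closure and biomimetic allyl cation–alkyne cyclisation to a ketone for the first half, and the solvolytic opening of 2-carene and its epoxide to p-menth-2-en-8-ols (cyclopropylcarbinyl–homoallyl rearrangement) for the second half; what is new is their relay through one alkene in one flask and the closure onto a fully substituted allyl terminus. Ring A closes 6-exo-dig at the alkyne (the allyl unit ends up inside the ring, as in the terpinyl closure), and the temporary cyclopropane is the only ring that is lost. C10 is set by attack of the tethered alkyne on the face of ring B opposite the gem-dimethylcyclopropane, C4 by anti-SE2'-type protonation opposite the breaking C6–C11 bond (also the face free of the C10 methyl group), C1 by acid equilibration of the ketone to the equatorial aroyl group, and C7 is carried over from carvone. The step needs bonding at C1 and not C1' (secured by the electron-rich aryl group, which polarises the alkyne and stabilises only the C1' vinyl cation, and by six- versus seven-membered ring size), ionisation before any alkene protonation (secured by running the first stage at −78 °C), and C6–C11 rather than C6–C7 cleavage (tertiary versus secondary cation).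

Step 10
Reactants: 17 (1S,4R,7S,10R)-1-[2,4,6-tris(benzyloxy)benzoyl]eudesm-5-en-11-ol
Product: 18 (1S,4R,7S,10R)-1-{1-hydroxy-3-methyl-1-[2,4,6-tris(benzyloxy)phenyl]butyl}eudesm-5-en-11-ol (both C1' carbinol epimers)
Conditions: i-BuLi, CeCl3, THF, −78 → −20 °C
Reagents that add atoms: isobutyllithium, [Li]CC(C)C
Why: Organocerium 1,2-addition, chosen because the weakly basic, oxophilic reagent adds to hindered enolisable ketones without beta-hydride reduction; one equivalent is spent on the C11 hydroxyl and the new carbinol centre is erased in step 11.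

Step 11
Reactants: 18 (1S,4R,7S,10R)-1-{1-hydroxy-3-methyl-1-[2,4,6-tris(benzyloxy)phenyl]butyl}eudesm-5-en-11-ol
Product: 19 (1R,4R,7S,10R)-1-{(1S)-3-methyl-1-[2,4,6-tris(benzyloxy)phenyl]butyl}eudesm-5-en-11-ol
Conditions: Et3SiH, CF3CO2H, CH2Cl2, −78 → −40 °C
Reagents that add atoms: none
Why: Ionic hydrogenation: only the trialkoxybenzylic alcohol ionises at this temperature (the C11 alcohol and the C5=C6 alkene need far stronger forcing), and in the planar cation A1,3 strain turns the C1–H bond towards the ortho benzyloxy group, so that quaternary C10 blocks one face and hydride enters from the C2 side, which should give the (1'S) centre.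

Step 12
Reactants: 19 (1R,4R,7S,10R)-1-{(1S)-3-methyl-1-[2,4,6-tris(benzyloxy)phenyl]butyl}eudesm-5-en-11-ol
Product: 20 2-{(1S)-1-[(1R,4R,7S,10R)-11-hydroxyeudesm-5-en-1-yl]-3-methylbutyl}benzene-1,3,5-triol
Conditions: H2 (1 atm), Pd/C, EtOAc–EtOH, rt, stopped at three equivalents of H2
Reagents that add atoms: none
Why: Catalytic hydrogenolysis of aryl benzyl ethers, which should be much faster than hydrogenation of the trisubstituted C5=C6 alkene shielded by quaternary C10, the C4 methyl group and the C7 branch.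

Step 13
Reactants: 20 2-{(1S)-1-[(1R,4R,7S,10R)-11-hydroxyeudesm-5-en-1-yl]-3-methylbutyl}benzene-1,3,5-triol
Product: 22 CNP0108656.4 (target), via bis(iminium) salt 21 (not isolated)
Conditions: POCl3, DMF, EtOAc, 0 °C → rt; then H2O, rt
Reagents that add atoms: N,N-dimethylformamide, CN(C)C=O; water, O
Why: Double Vilsmeier–Haack formylation of an alkylphloroglucinol, whose two remaining ring positions are each flanked by two hydroxyl groups and should react with a measured amount of the chloroiminium salt far faster than the hindered tertiary alcohol does.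

**Compound list**

1 | (S)-(+)-carvone | CC1=CC[C@@H](CC1=O)C(C)=C | starting material
2 | (5S)-5-(2-chloropropan-2-yl)-2-methylcyclohex-2-en-1-one | CC1=CC[C@@H](CC1=O)C(C)(C)Cl | intermediate
3 | (1R,6S)-3,7,7-trimethylbicyclo[4.1.0]hept-3-en-2-one | CC1=CC[C@H]2[C@@H](C1=O)C2(C)C | intermediate
4 | lithium (1R,6S)-3,7,7-trimethylbicyclo[4.1.0]hept-2-en-2-olate | CC1=C(O[Li])[C@@H]2[C@H](CC1)C2(C)C | intermediate
5 | (1R,6S)-3,7,7-trimethylbicyclo[4.1.0]hept-2-en-2-yl trifluoromethanesulfonate | CC1=C(OS(=O)(=O)C(F)(F)F)[C@@H]2[C@H](CC1)C2(C)C | intermediate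
6 | (1R,6S)-2-(1-ethoxyethenyl)-3,7,7-trimethylbicyclo[4.1.0]hept-2-ene | CC1=C(C(=C)OCC)[C@@H]2[C@H](CC1)C2(C)C | intermediate
7 | 1-[(1R,6S)-3,7,7-trimethylbicyclo[4.1.0]hept-2-en-2-yl]ethan-1-one | CC1=C(C(C)=O)[C@@H]2[C@H](CC1)C2(C)C | intermediate
8 | 1,3,5-tris(benzyloxy)benzene | c1ccc(COc2cc(OCc3ccccc3)cc(OCc3ccccc3)c2)cc1 | starting material
9 | 1,3,5-tris(benzyloxy)-2-iodobenzene | Ic1c(OCc2ccccc2)cc(OCc2ccccc2)cc1OCc1ccccc1 | intermediate
10 | but-3-yn-1-ol | C#CCCO | starting material
11 | 4-[2,4,6-tris(benzyloxy)phenyl]but-3-yn-1-ol | OCCC#Cc1c(OCc2ccccc2)cc(OCc2ccccc2)cc1OCc1ccccc1 | intermediate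
12 | 1,3,5-tris(benzyloxy)-2-(4-bromobut-1-yn-1-yl)benzene | BrCCC#Cc1c(OCc2ccccc2)cc(OCc2ccccc2)cc1OCc1ccccc1 | intermediate
13 | {4-[2,4,6-tris(benzyloxy)phenyl]but-3-yn-1-yl}magnesium bromide | Br[Mg]CCC#Cc1c(OCc2ccccc2)cc(OCc2ccccc2)cc1OCc1ccccc1 | intermediate
14 | 6-[2,4,6-tris(benzyloxy)phenyl]-2-[(1R,6S)-3,7,7-trimethylbicyclo[4.1.0]hept-2-en-2-yl]hex-5-yn-2-ol (carbinol epimers) | CC1=C(C(C)(O)CCC#Cc2c(OCc3ccccc3)cc(OCc3ccccc3)cc2OCc2ccccc2)[C@@H]2[C@H](CC1)C2(C)C | intermediate
15 | enol trifluoroacetate of 16 (alkene geometry open) | O=C(OC(c1c(OCc2ccccc2)cc(OCc2ccccc2)cc1OCc1ccccc1)=C1CCC(C)=C2[C@@H]3[C@H](CC[C@]12C)C3(C)C)C(F)(F)F | intermediate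
16 | (1S,6R,7S,10R)-1-[2,4,6-tris(benzyloxy)benzoyl]-6,11-cycloeudesm-4-ene | O=C(c1c(OCc2ccccc2)cc(OCc2ccccc2)cc1OCc1ccccc1)[C@H]1CCC(C)=C2[C@@H]3[C@H](CC[C@]12C)C3(C)C | intermediate
17 | (1S,4R,7S,10R)-1-[2,4,6-tris(benzyloxy)benzoyl]eudesm-5-en-11-ol | O=C(c1c(OCc2ccccc2)cc(OCc2ccccc2)cc1OCc1ccccc1)[C@H]1CC[C@@H](C)C2=C[C@@H](C(C)(C)O)CC[C@@]21C | intermediate
18 | (1S,4R,7S,10R)-1-{1-hydroxy-3-methyl-1-[2,4,6-tris(benzyloxy)phenyl]butyl}eudesm-5-en-11-ol (C1' epimers) | CC(C)CC(O)(c1c(OCc2ccccc2)cc(OCc2ccccc2)cc1OCc1ccccc1)[C@H]1CC[C@@H](C)C2=C[C@@H](C(C)(C)O)CC[C@@]21C | intermediate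
19 | (1R,4R,7S,10R)-1-{(1S)-3-methyl-1-[2,4,6-tris(benzyloxy)phenyl]butyl}eudesm-5-en-11-ol | CC(C)C[C@H](c1c(OCc2ccccc2)cc(OCc2ccccc2)cc1OCc1ccccc1)[C@H]1CC[C@@H](C)C2=C[C@@H](C(C)(C)O)CC[C@@]21C | intermediate
20 | 2-{(1S)-1-[(1R,4R,7S,10R)-11-hydroxyeudesm-5-en-1-yl]-3-methylbutyl}benzene-1,3,5-triol | CC(C)C[C@H](c1c(O)cc(O)cc1O)[C@H]1CC[C@@H](C)C2=C[C@@H](C(C)(C)O)CC[C@@]21C | intermediate
21 | bis(dimethyliminium) dichloride of the target | CC(C)C[C@H](c1c(O)c(C=[N+](C)C)c(O)c(C=[N+](C)C)c1O)[C@H]1CC[C@@H](C)C2=C[C@@H](C(C)(C)O)CC[C@@]21C.[Cl-].[Cl-] | intermediate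
22 | CNP0108656.4, 5-{(1S)-1-[(1R,4R,7S,10R)-11-hydroxyeudesm-5-en-1-yl]-3-methylbutyl}-2,4,6-trihydroxybenzene-1,3-dicarbaldehyde | CC(C)C[C@H](c1c(O)c(C=O)c(O)c(C=O)c1O)[C@H]1CC[C@@H](C)C2=C[C@@H](C(C)(C)O)CC[C@@]21C | target

**Step count**

Total step count: 13. Longest linear sequence: 10 (steps 1–4 and 8–13).

**Steps most likely to fail**

**Step 9.**
- The relay may break down through opening of the vinylcyclopropane before the alcohol ionises.
- It may also fail through plain hydration of the alkyne without ring closure, through proton loss from the allyl cation to trienes, or through protonation of C4 from the wrong face.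
- The fallback closes ring A by a Diels–Alder reaction and sets out from 5 and 9.
- Triflate 5 is coupled with isopropenylboronic acid pinacol ester (Suzuki–Miyaura, PdCl2(dppf), K3PO4) to (1R,6S)-3,7,7-trimethyl-2-(prop-1-en-2-yl)bicyclo[4.1.0]hept-2-ene F1.
- Iodide 9 is lithiated (n-BuLi) and added to acrolein to give 1-[2,4,6-tris(benzyloxy)phenyl]prop-2-en-1-ol F2. MnO2 oxidises F2 to 1-[2,4,6-tris(benzyloxy)phenyl]prop-2-en-1-one F3.
- Heating F1 with F3 (or Et2AlCl at low temperature) should give the ortho-oriented adduct formed on the face opposite the cyclopropane. This adduct is 16, now isolated.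
- Dilute aqueous acid then opens 16, and the route is rejoined at 17.

**Step 10.**
- Steric shielding of the carbonyl group by the two ortho benzyloxy groups and by C10 may lead to enolisation or to no addition at all.
- The fallback sets out from 17. It builds the isobutyl group at the remote carbon and sets C1' by hydroboration.
- The much smaller MeLi/CeCl3 reagent gives the methyl carbinol 1-{1-hydroxy-1-[2,4,6-tris(benzyloxy)phenyl]ethyl}eudesm-5-en-11-ol F4.
- PPTS dehydrates F4 to the styrene 1-{1-[2,4,6-tris(benzyloxy)phenyl]ethenyl}eudesm-5-en-11-ol F5.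
- 9-BBN adds boron to the CH2 terminus and hydrogen to C1' on the face away from C10, giving the B-alkyl-9-BBN adduct F6. The C11 hydroxyl is borinated for the time being and freed on work-up.
- Suzuki–Miyaura coupling of F6 with 2-bromopropene (PdCl2(dppf), Cs2CO3) gives the methallyl compound 1-{(1S)-3-methyl-1-[2,4,6-tris(benzyloxy)phenyl]but-3-en-1-yl}eudesm-5-en-11-ol F7.
- The conditions of step 12 then saturate the 1,1-disubstituted alkene while they cleave the benzyl ethers, so the route is rejoined at 20.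

**Step 13.**
- The chloroiminium salt and the HCl it releases may ionise or dehydrate the tertiary C11 alcohol before both ring positions are formylated.
- The fallback sets out from 19 and formylates under basic conditions before deprotection.
- NBS (two equivalents, CH2Cl2, −78 °C) gives the 3,5-dibromo-2,4,6-tris(benzyloxy)phenyl compound F8.
- Bromine–lithium exchange with excess t-BuLi and quenching with DMF gives the tribenzyl ether of the target F9.
- Hydrogenolysis (H2, Pd/C) of F9 rejoins the route at 22.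

**Further compounds**

F1 | step 9 | (1R,6S)-3,7,7-trimethyl-2-(prop-1-en-2-yl)bicyclo[4.1.0]hept-2-ene | CC1=C(C(C)=C)[C@@H]2[C@H](CC1)C2(C)C
F2 | step 9 | 1-[2,4,6-tris(benzyloxy)phenyl]prop-2-en-1-ol | C=CC(O)c1c(OCc2ccccc2)cc(OCc2ccccc2)cc1OCc1ccccc1
F3 | step 9 | 1-[2,4,6-tris(benzyloxy)phenyl]prop-2-en-1-one | C=CC(=O)c1c(OCc2ccccc2)cc(OCc2ccccc2)cc1OCc1ccccc1
F4 | step 10 | 1-{1-hydroxy-1-[2,4,6-tris(benzyloxy)phenyl]ethyl}eudesm-5-en-11-ol | CC(O)(c1c(OCc2ccccc2)cc(OCc2ccccc2)cc1OCc1ccccc1)[C@H]1CC[C@@H](C)C2=C[C@@H](C(C)(C)O)CC[C@@]21C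
F5 | step 10 | 1-{1-[2,4,6-tris(benzyloxy)phenyl]ethenyl}eudesm-5-en-11-ol | C=C(c1c(OCc2ccccc2)cc(OCc2ccccc2)cc1OCc1ccccc1)[C@H]1CC[C@@H](C)C2=C[C@@H](C(C)(C)O)CC[C@@]21C
F6 | step 10 | B-alkyl-9-BBN adduct of F5 (drawn with free C11 hydroxyl) | C1CC2CCCC(C1)B2C[C@H](c1c(OCc2ccccc2)cc(OCc2ccccc2)cc1OCc1ccccc1)[C@H]1CC[C@@H](C)C2=C[C@@H](C(C)(C)O)CC[C@@]21C
F7 | step 10 | 1-{(1S)-3-methyl-1-[2,4,6-tris(benzyloxy)phenyl]but-3-en-1-yl}eudesm-5-en-11-ol | CC(=C)C[C@H](c1c(OCc2ccccc2)cc(OCc2ccccc2)cc1OCc1ccccc1)[C@H]1CC[C@@H](C)C2=C[C@@H](C(C)(C)O)CC[C@@]21C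
F8 | step 13 | 1-{(1S)-1-[3,5-dibromo-2,4,6-tris(benzyloxy)phenyl]-3-methylbutyl}eudesm-5-en-11-ol | CC(C)C[C@H](c1c(OCc2ccccc2)c(Br)c(OCc2ccccc2)c(Br)c1OCc1ccccc1)[C@H]1CC[C@@H](C)C2=C[C@@H](C(C)(C)O)CC[C@@]21C
F9 | step 13 | tribenzyl ether of the target | CC(C)C[C@H](c1c(OCc2ccccc2)c(C=O)c(OCc2ccccc2)c(C=O)c1OCc1ccccc1)[C@H]1CC[C@@H](C)C2=C[C@@H](C(C)(C)O)CC[C@@]21C
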